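A direct plan would keep rings A and B as purchased arenes and close ring C last: three protecting-group alkylations, a nitroaldol condensation, an amine-catalysed oxa-Michael/Henry domino to the 3-nitro-2H-chromene A1, hydride reduction and Nef unmasking to the flavan-3-one A2, ketone reduction, bis-aroylation and hydrogenolysis.
Its weakest operations would be:
- the domino closure to A1, where C2 would be set through a reversible oxa-Michael addition, so the ee would depend on which adduct closes faster and on a recrystallisation;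
- the reductive Nef unmasking to A2 on late material, where C2 would be benzylic, alpha to the new ketone and beta to a phenoxide leaving group, so enolisation or retro-oxa-Michael opening would erase it;
- the borohydride reduction of A2, where C3 would be set by substrate bias alone, the cis epimer would have to be removed, and the free 3-OH would then have to be spared in the aroylation.
Three of its nine steps would only place protecting groups (two under mono-anion regiocontrol) before any skeletal bond was made.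

Plan of the new route.
The retrosynthesis cuts all three bonds to C8a (O1–C8a, C4a–C8a, C8–C8a), leaving an acyclic δ-hydroxy β-benzyloxy enone and a one-carbon thiocarbonyl unit; then C4a–C5 (acyl cross-coupling) and C2–C3 (anti-alkoxyallylation of the ring B aldehyde).
Ring B is bought; ring C and then ring A arise in one flask from the open chain.
The feature used: ring A is a phloroglucinol, so C4a–C5–C6–C7–C8 is an acetoacetyl-type chain (C5 ketone, C7 benzyl enol ether), and C8a, bonded to O1, C4a and C8, sits at the carbonic acid level and can enter as one thiocarbonyl carbon that is substituted three times.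
C2 and C3 are set together under catalyst control on acyclic material, are never alpha to a carbonyl or nitro group, and are not touched by the ring closures.
O5 and O7 are differentiated by the chain itself and O3 arrives benzylated, so the aroylation needs no selectivity.

Key step: step 7

Assumption: the sense of induction of the chiral phosphoric acid in step 3 is taken from the parent allylboration of aryl aldehydes (the (R)-acid attacks the Re face), so the (S)-acid is specified and the other enantiomer would be used if a first run showed the reverse; 3-(benzyloxy)-4-hydroxybenzaldehyde and 3,4,5-tris(benzyloxy)benzoyl chloride are taken as catalogue compounds.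

Step 1
Reactants: 1 3-(benzyloxy)-4-hydroxybenzaldehyde; 2 chlorotriisopropylsilane
Product: 3 3-(benzyloxy)-4-[(triisopropylsilyl)oxy]benzaldehyde
Conditions: i-Pr3SiCl (1.1 equiv), imidazole (2 equiv), DMF, rt
Reagents that add atoms: chlorotriisopropylsilane, CC(C)[Si](Cl)(C(C)C)C(C)C
Why: Imidazole-promoted O-silylation of the phenol; the aryl triisopropylsilyl ether should survive the borane, the palladium coupling and silazide bases, fall to fluoride later, and as a weak donor temper ionisation at the future benzylic C2.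

Step 2
Reactants: 4 benzyl prop-2-yn-1-yl ether; 5 pinacolborane
Product: 6 (E)-2-[3-(benzyloxy)prop-1-en-1-yl]-4,4,5,5-tetramethyl-1,3,2-dioxaborolane
Conditions: pinacolborane (1.1 equiv), Cp2Zr(H)Cl (5 mol%), Et3N (10 mol%), neat, 60 °C
Reagents that add atoms: pinacolborane, CC1(C)OBOC1(C)C
Why: Zirconocene-hydride-catalysed hydroboration of a terminal alkyne, a syn anti-Markovnikov addition that should give only the (E)-1-alkenylboronate.

Step 3
Reactants: 3 3-(benzyloxy)-4-[(triisopropylsilyl)oxy]benzaldehyde; 6 (E)-2-[3-(benzyloxy)prop-1-en-1-yl]-4,4,5,5-tetramethyl-1,3,2-dioxaborolane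
Product: 8 (1R,2S)-2-(benzyloxy)-1-{3-(benzyloxy)-4-[(triisopropylsilyl)oxy]phenyl}but-3-en-1-ol, via (E)-γ-(benzyloxy)allyl pinacolboronate 7 (not isolated)
Conditions: 6 (1.3 equiv), [Ir(cod)2]BF4 (2.5 mol%), PCy3 (5 mol%), ClCH2CH2Cl, rt, 1 h; then 3 (1.0 equiv), (S)-TRIP [(S)-3,3'-bis(2,4,6-triisopropylphenyl)-1,1'-binaphthyl-2,2'-diyl hydrogen phosphate] (5 mol%), 4 Å molecular sieves, −20 °C → rt; aq. NaHCO3
Reagents that add atoms: none
Why: Cationic monovalent iridium moves the C=C of 6 one position toward oxygen to the (E)-γ-alkoxyallylboronate 7 (driven by enol-ether conjugation), which adds to the aldehyde in a chiral phosphoric acid-catalysed allylboration (Antilla type) through a closed chair transition state with the aryl and the E-γ-benzyloxy group equatorial, so that the anti relation of C1–OH and C2–OBn follows from the E geometry and the 1R configuration from Si-face attack directed by the (S)-acid.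

Step 4
Reactants: 9 but-2-ynoic acid; 10 benzyl alcohol
Product: 11 (2E)-3-(benzyloxy)but-2-enoic acid
Conditions: BnOH (4 equiv), NaH (2.3 equiv), THF, 0 → 65 °C; then cold aq. HCl to pH 4
Reagents that add atoms: benzyl alcohol, OCc1ccccc1
Why: Oxa-Michael addition of benzyl oxide to the ynoate, with the thermodynamic E isomer (benzyloxy trans to the carboxyl, methyl cis) reached through reversible alkoxide addition–elimination.

Step 5
Reactants: 11 (2E)-3-(benzyloxy)but-2-enoic acid; 12 thiophenol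
Product: 13 S-phenyl (2E)-3-(benzyloxy)but-2-enethioate
Conditions: PhSH (1.1 equiv), DCC (1.1 equiv), DMAP (5 mol%), CH2Cl2, 0 °C → rt
Reagents that add atoms: thiophenol, Sc1ccccc1
Why: Steglich thioesterification, in which the vinylogous carbonate is too poor a Michael acceptor to take up the thiol, so the enol ether geometry should be kept.

Step 6
Reactants: 8 (1R,2S)-2-(benzyloxy)-1-{3-(benzyloxy)-4-[(triisopropylsilyl)oxy]phenyl}but-3-en-1-ol; 13 S-phenyl (2E)-3-(benzyloxy)but-2-enethioate
Product: 15 (2E,7S,8R)-2,7-bis(benzyloxy)-8-{3-(benzyloxy)-4-[(triisopropylsilyl)oxy]phenyl}-8-hydroxyoct-2-en-4-one, via B-alkyl-9-BBN adduct 14 (not isolated)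
Conditions: 9-BBN dimer (1.1 equiv), THF, 0 °C → rt; then 13 (1.0 equiv), Pd(PPh3)4 (5 mol%), copper thiophene-2-carboxylate Cu(O2CC4H3S) (1.6 equiv), Cs2CO3 (1.5 equiv), THF, 45 °C; aq. NaHCO3
Reagents that add atoms: none
Why: Terminal anti-Markovnikov hydroboration (the hydroxyl consumes one B–H) followed by Liebeskind–Srogl coupling of the B-alkyl borane with the thiol ester, in which zerovalent palladium inserts into the acyl–sulfur bond and the monovalent copper carboxylate takes up the thiolate and drives transmetalation, so the ketone should form without touching the enol ether or either stereocentre.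

Step 7
Reactants: 15 (2E,7S,8R)-2,7-bis(benzyloxy)-8-{3-(benzyloxy)-4-[(triisopropylsilyl)oxy]phenyl}-8-hydroxyoct-2-en-4-one; 16 O-phenyl carbonochloridothioate
Product: 20 (2R,3S)-3,7-bis(benzyloxy)-2-{3-(benzyloxy)-4-[(triisopropylsilyl)oxy]phenyl}-3,4-dihydro-2H-chromen-5-ol, via O-alkyl O-phenyl thionocarbonate 17 (not isolated), via lithium enethiolate of the β-oxo thionolactone 18 (not isolated), via cyclic α-oxo ketene O,S-acetal 19 (not isolated)
Conditions: 15 (0.03 M in THF), NaN(SiMe3)2 (1.0 equiv), −78 °C, then 16 (1.0 equiv), −78 °C, 30 min; LiN(SiMe3)2 (2.2 equiv), −78 → −30 °C; MeI (1.1 equiv), −30 → 0 °C; KN(SiMe3)2 (2.5 equiv), −78 → 0 °C; aq. NH4Cl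
Reagents that add atoms: O-phenyl carbonochloridothioate, S=C(Cl)Oc1ccccc1
Why: Proposed new method: the sodium alkoxide of 15 (formed kinetically at −78 °C; the vinylogous-ester carbonyl should not trap it as a hemiketal) is thioacylated to 17, which tethers the future C8a to O1, and LiN(SiMe3)2 then forms the kinetic α′-enolate at C4a, which attacks the thiocarbonyl in a 6-exo-trig Claisen-type thioacylation (closest known type: condensation of ketone enolates with xanthates or thionocarbonates to β-oxo thionoesters), expels phenoxide and closes ring C as the enethiolate 18, which MeI S-methylates to the α-oxo ketene O,S-acetal 19. KN(SiMe3)2 then removes a γ-proton at C8 of the benzyloxy-enone, and the 3-oxidohexatriene C8=C7–C6=C5–C4a=C8a closes the C8–C8a bond of ring A by 6π-electrocyclisation (equally a 6-endo-trig conjugate addition), closest known type the aromatic annulation of α-oxo ketene dithioacetals by carbanion addition–elimination (Junjappa–Ila). β-Elimination of methanethiolate and tautomerisation of the dienone give the phenoxide, so that the ketone carbon C5 becomes the free phenol and the enol-ether carbon C7 stays benzylated. No stereocentre is formed, and neither C2 nor C3 is alpha to a carbanionic or carbonyl carbon at any stage, so both should be carried through unchanged. The step needs α′- before γ-deprotonation in the first closure, which the kinetic base and the tether secure (only the C4a enolate reaches the thiocarbonyl through a six-membered transition state), and retention of O1 at C8a, which the leaving-group order secures (phenoxide and methanethiolate, pKa about 10, leave before the alkoxide O1, pKa about 16). S- rather than O-methylation of 18 follows from the softness of sulfur and of MeI.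

Step 8
Reactants: 20 (2R,3S)-3,7-bis(benzyloxy)-2-{3-(benzyloxy)-4-[(triisopropylsilyl)oxy]phenyl}-3,4-dihydro-2H-chromen-5-ol; 21 3,4,5-tris(benzyloxy)benzoyl chloride
Product: 23 (2R,3S)-3,7-bis(benzyloxy)-2-{3-(benzyloxy)-4-[3,4,5-tris(benzyloxy)benzoyloxy]phenyl}-3,4-dihydro-2H-chromen-5-yl 3,4,5-tris(benzyloxy)benzoate, via 3,7,3'-tri-O-benzylcatechin 22 (not isolated)
Conditions: Bu4NF (1.1 equiv), THF, 0 °C, 15 min; then Et3N (5 equiv), DMAP (0.2 equiv), 21 (2.6 equiv), CH2Cl2, 0 °C → rt
Reagents that add atoms: 3,4,5-tris(benzyloxy)benzoyl chloride, O=C(Cl)c1cc(OCc2ccccc2)c(OCc2ccccc2)c(OCc2ccccc2)c1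
Why: Fluoride cleaves only the aryl silyl ether, and the two phenoxides (O5 and O4') are then aroylated under DMAP nucleophilic catalysis; since O3, O7 and O3' are benzyl ethers, the acylation is exhaustive and needs no selectivity.

Step 9
Reactants: 23 (2R,3S)-3,7-bis(benzyloxy)-2-{3-(benzyloxy)-4-[3,4,5-tris(benzyloxy)benzoyloxy]phenyl}-3,4-dihydro-2H-chromen-5-yl 3,4,5-tris(benzyloxy)benzoate
Product: 24 (+)-catechin 5,4'-di-O-gallate
Conditions: H2 (1 atm), Pd(OH)2/C (20 wt%), THF/MeOH (1:1), rt; filtration, evaporation below 30 °C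
Reagents that add atoms: none
Why: Global hydrogenolysis of nine benzyl ethers (the secondary alkyl ether at O3 being the slowest) under neutral conditions, which should leave the aryl esters, the C2–O1 ring ether and both stereocentres intact and avoid base-induced migration of the 4'-galloyl group to O3'.

Compound list
1 | 3-(benzyloxy)-4-hydroxybenzaldehyde | O=Cc1ccc(O)c(OCc2ccccc2)c1 | starting material
2 | chlorotriisopropylsilane | CC(C)[Si](Cl)(C(C)C)C(C)C | starting material
3 | 3-(benzyloxy)-4-[(triisopropylsilyl)oxy]benzaldehyde | O=Cc1ccc(O[Si](C(C)C)(C(C)C)C(C)C)c(OCc2ccccc2)c1 | intermediate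
4 | benzyl prop-2-yn-1-yl ether | C#CCOCc1ccccc1 | starting material
5 | pinacolborane | CC1(C)OBOC1(C)C | starting material
6 | (E)-2-[3-(benzyloxy)prop-1-en-1-yl]-4,4,5,5-tetramethyl-1,3,2-dioxaborolane | CC1(C)OB(/C=C/COCc2ccccc2)OC1(C)C | intermediate
7 | (E)-2-[3-(benzyloxy)prop-2-en-1-yl]-4,4,5,5-tetramethyl-1,3,2-dioxaborolane | CC1(C)OB(C/C=C/OCc2ccccc2)OC1(C)C | intermediate
8 | (1R,2S)-2-(benzyloxy)-1-{3-(benzyloxy)-4-[(triisopropylsilyl)oxy]phenyl}but-3-en-1-ol | C=C[C@H](OCc1ccccc1)[C@H](O)c1ccc(O[Si](C(C)C)(C(C)C)C(C)C)c(OCc2ccccc2)c1 | intermediate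
9 | but-2-ynoic acid | CC#CC(=O)O | starting material
10 | benzyl alcohol | OCc1ccccc1 | starting material
11 | (2E)-3-(benzyloxy)but-2-enoic acid | C/C(OCc1ccccc1)=C\C(=O)O | intermediate
12 | thiophenol | Sc1ccccc1 | starting material
13 | S-phenyl (2E)-3-(benzyloxy)but-2-enethioate | C/C(OCc1ccccc1)=C\C(=O)Sc1ccccc1 | intermediate
14 | 9-[(3S,4R)-3-(benzyloxy)-4-(9-borabicyclo[3.3.1]nonan-9-yloxy)-4-{3-(benzyloxy)-4-[(triisopropylsilyl)oxy]phenyl}butyl]-9-borabicyclo[3.3.1]nonane | C(C[C@H](OCc1ccccc1)[C@H](OB1C2CCCC1CCC2)c1ccc(O[Si](C(C)C)(C(C)C)C(C)C)c(OCc2ccccc2)c1)B1C2CCCC1CCC2 | intermediate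
15 | (2E,7S,8R)-2,7-bis(benzyloxy)-8-{3-(benzyloxy)-4-[(triisopropylsilyl)oxy]phenyl}-8-hydroxyoct-2-en-4-one | C/C(OCc1ccccc1)=C\C(=O)CC[C@H](OCc1ccccc1)[C@H](O)c1ccc(O[Si](C(C)C)(C(C)C)C(C)C)c(OCc2ccccc2)c1 | intermediate
16 | O-phenyl carbonochloridothioate (phenyl chlorothionoformate) | S=C(Cl)Oc1ccccc1 | starting material
17 | O-[(1R,2S,6E)-2,7-bis(benzyloxy)-1-{3-(benzyloxy)-4-[(triisopropylsilyl)oxy]phenyl}-5-oxooct-6-en-1-yl] O-phenyl carbonothioate | C/C(OCc1ccccc1)=C\C(=O)CC[C@H](OCc1ccccc1)[C@H](OC(=S)Oc1ccccc1)c1ccc(O[Si](C(C)C)(C(C)C)C(C)C)c(OCc2ccccc2)c1 | intermediate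
18 | lithium (5S,6R)-5-(benzyloxy)-3-[(2E)-3-(benzyloxy)but-2-enoyl]-6-{3-(benzyloxy)-4-[(triisopropylsilyl)oxy]phenyl}-5,6-dihydro-4H-pyran-2-thiolate | [Li+].[S-]C1=C(C(=O)/C=C(\C)OCc2ccccc2)C[C@H](OCc2ccccc2)[C@@H](c2ccc(O[Si](C(C)C)(C(C)C)C(C)C)c(OCc3ccccc3)c2)O1 | intermediate
19 | (2E)-3-(benzyloxy)-1-[(2R,3S)-3-(benzyloxy)-2-{3-(benzyloxy)-4-[(triisopropylsilyl)oxy]phenyl}-6-(methylsulfanyl)-3,4-dihydro-2H-pyran-5-yl]but-2-en-1-one | CSC1=C(C(=O)/C=C(\C)OCc2ccccc2)C[C@H](OCc2ccccc2)[C@@H](c2ccc(O[Si](C(C)C)(C(C)C)C(C)C)c(OCc3ccccc3)c2)O1 | intermediate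
20 | (2R,3S)-3,7-bis(benzyloxy)-2-{3-(benzyloxy)-4-[(triisopropylsilyl)oxy]phenyl}-3,4-dihydro-2H-chromen-5-ol | Oc1cc(OCc2ccccc2)cc2c1C[C@H](OCc1ccccc1)[C@@H](c1ccc(O[Si](C(C)C)(C(C)C)C(C)C)c(OCc3ccccc3)c1)O2 | intermediate
21 | 3,4,5-tris(benzyloxy)benzoyl chloride | O=C(Cl)c1cc(OCc2ccccc2)c(OCc2ccccc2)c(OCc2ccccc2)c1 | starting material
22 | (2R,3S)-3,7-bis(benzyloxy)-2-[3-(benzyloxy)-4-hydroxyphenyl]-3,4-dihydro-2H-chromen-5-ol (3,7,3'-tri-O-benzylcatechin) | Oc1cc(OCc2ccccc2)cc2c1C[C@H](OCc1ccccc1)[C@@H](c1ccc(O)c(OCc3ccccc3)c1)O2 | intermediate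
23 | (2R,3S)-3,7-bis(benzyloxy)-2-{3-(benzyloxy)-4-[3,4,5-tris(benzyloxy)benzoyloxy]phenyl}-3,4-dihydro-2H-chromen-5-yl 3,4,5-tris(benzyloxy)benzoate | O=C(Oc1cc(OCc2ccccc2)cc2c1C[C@H](OCc1ccccc1)[C@@H](c1ccc(OC(=O)c3cc(OCc4ccccc4)c(OCc4ccccc4)c(OCc4ccccc4)c3)c(OCc3ccccc3)c1)O2)c1cc(OCc2ccccc2)c(OCc2ccccc2)c(OCc2ccccc2)c1 | intermediate
24 | (+)-catechin 5,4'-di-O-gallate, (2R,3S)-3,7-dihydroxy-2-[3-hydroxy-4-(3,4,5-trihydroxybenzoyloxy)phenyl]-3,4-dihydro-2H-chromen-5-yl 3,4,5-trihydroxybenzoate | O=C(Oc1ccc([C@H]2Oc3cc(O)cc(OC(=O)c4cc(O)c(O)c(O)c4)c3C[C@@H]2O)cc1O)c1cc(O)c(O)c(O)c1 | target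

Total step count: 9. Longest linear sequence: 6 (steps 1, 3, 6, 7, 8, 9).

Steps most likely to fail

Step 7 (bears the label). What may go wrong:
- γ- instead of α′-enolisation, or intermolecular thioacylation, in the first closure;
- displacement of the C7 benzyloxy group by liberated thiolate;
- the dienolate failing to reach the folded conformation, so that ring A does not close.

Fallback (thermal hexatriene electrocyclisation with elimination; sets out from 15, rejoins at 22): the sequence is stopped after the MeI stage and the cyclic α-oxo ketene O,S-acetal 19 is isolated. Soft enolisation (t-BuMe2SiOTf, Et3N, CH2Cl2, −78 → 0 °C) should convert its benzyloxy-enone into the neutral 2-silyloxy triene, the silyl dienol ether F1. Heating (toluene, 110 °C, 2,6-lutidine) should close it by 6π-electrocyclisation and, after loss of methanethiol, give the 5-O-silyl chroman F2. In step 8, Bu4NF (2.2 equiv) would then remove both silyl groups and give 22.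

Step 3. What may go wrong:
- erosion of the E geometry of 7 before the allylboration, which would give the syn diastereomer;
- low facial selectivity with the electron-rich aldehyde;
- iridium-hydride migration of the terminal alkene of the product toward the ether oxygen.

Fallback (sets out from 3, rejoins at 8): iridium-catalysed transfer-hydrogenative anti-(α-acyloxy)allylation should give the anti hydroxy benzoate F3. Conditions: 3, prop-2-ene-1,1-diyl dibenzoate, [Ir(cod)Cl]2, the SEGPHOS enantiomer that gives the 1R carbinol, 4-cyano-3-nitrobenzoic acid, K3PO4, propan-2-ol, THF, 60 °C. Et3SiCl/imidazole would give the silyl ether F4. i-Bu2AlH (CH2Cl2, −78 °C) would cleave the benzoate to the allylic alcohol F5. Neutral benzylation with 2-(benzyloxy)-1-methylpyridinium triflate and MgO (PhCF3, 85 °C) would give the benzyl ether F6. Pyridinium p-toluenesulfonate in MeOH would remove the triethylsilyl group and give 8.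

Step 6. What may go wrong:
- slow transmetalation of the O-borylated B-alkyl borane;
- protodeboronation or β-hydride elimination at alkylpalladium.

Fallback (sets out from 8, rejoins at 15): linear hydroformylation (Rh(acac)(CO)2, BIPHEPHOS, CO/H2 1:1, 5 bar, THF, 60 °C) should give the δ-lactol F7. Oxidation (TEMPO cat., PhI(OAc)2, CH2Cl2) should give the δ-lactone F8. Addition of 1-propynyllithium (THF, −78 °C; aq. NH4Cl) should give the hydroxy ynone F9. Phosphine-catalysed conjugate addition of benzyl alcohol (BnOH, PBu3 10 mol%, CH2Cl2, rt) should give the E enone 15.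

Further compounds
F1 | step 7 | (2R,3S)-3-(benzyloxy)-5-[(1E)-3-(benzyloxy)-1-{[tert-butyl(dimethyl)silyl]oxy}buta-1,3-dien-1-yl]-2-{3-(benzyloxy)-4-[(triisopropylsilyl)oxy]phenyl}-6-(methylsulfanyl)-3,4-dihydro-2H-pyran | C=C(OCc1ccccc1)/C=C(O[Si](C)(C)C(C)(C)C)\C1=C(SC)O[C@H](c2ccc(O[Si](C(C)C)(C(C)C)C(C)C)c(OCc3ccccc3)c2)[C@@H](OCc2ccccc2)C1
F2 | step 7 | tert-butyl{[(2R,3S)-3,7-bis(benzyloxy)-2-{3-(benzyloxy)-4-[(triisopropylsilyl)oxy]phenyl}-3,4-dihydro-2H-chromen-5-yl]oxy}dimethylsilane | CC(C)(C)[Si](C)(C)Oc1cc(OCc2ccccc2)cc2c1C[C@H](OCc1ccccc1)[C@@H](c1ccc(O[Si](C(C)C)(C(C)C)C(C)C)c(OCc3ccccc3)c1)O2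
F3 | step 3 | (1R,2S)-1-{3-(benzyloxy)-4-[(triisopropylsilyl)oxy]phenyl}-1-hydroxybut-3-en-2-yl benzoate | C=C[C@H](OC(=O)c1ccccc1)[C@H](O)c1ccc(O[Si](C(C)C)(C(C)C)C(C)C)c(OCc2ccccc2)c1
F4 | step 3 | (1R,2S)-1-{3-(benzyloxy)-4-[(triisopropylsilyl)oxy]phenyl}-1-[(triethylsilyl)oxy]but-3-en-2-yl benzoate | C=C[C@H](OC(=O)c1ccccc1)[C@H](O[Si](CC)(CC)CC)c1ccc(O[Si](C(C)C)(C(C)C)C(C)C)c(OCc2ccccc2)c1
F5 | step 3 | (1R,2S)-1-{3-(benzyloxy)-4-[(triisopropylsilyl)oxy]phenyl}-1-[(triethylsilyl)oxy]but-3-en-2-ol | C=C[C@H](O)[C@H](O[Si](CC)(CC)CC)c1ccc(O[Si](C(C)C)(C(C)C)C(C)C)c(OCc2ccccc2)c1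
F6 | step 3 | {[(1R,2S)-2-(benzyloxy)-1-{3-(benzyloxy)-4-[(triisopropylsilyl)oxy]phenyl}but-3-en-1-yl]oxy}triethylsilane | C=C[C@H](OCc1ccccc1)[C@H](O[Si](CC)(CC)CC)c1ccc(O[Si](C(C)C)(C(C)C)C(C)C)c(OCc2ccccc2)c1
F7 | step 6 | (5S,6R)-5-(benzyloxy)-6-{3-(benzyloxy)-4-[(triisopropylsilyl)oxy]phenyl}tetrahydro-2H-pyran-2-ol | OC1CC[C@H](OCc2ccccc2)[C@@H](c2ccc(O[Si](C(C)C)(C(C)C)C(C)C)c(OCc3ccccc3)c2)O1
F8 | step 6 | (5S,6R)-5-(benzyloxy)-6-{3-(benzyloxy)-4-[(triisopropylsilyl)oxy]phenyl}tetrahydro-2H-pyran-2-one | O=C1CC[C@H](OCc2ccccc2)[C@@H](c2ccc(O[Si](C(C)C)(C(C)C)C(C)C)c(OCc3ccccc3)c2)O1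
F9 | step 6 | (7S,8R)-7-(benzyloxy)-8-{3-(benzyloxy)-4-[(triisopropylsilyl)oxy]phenyl}-8-hydroxyoct-2-yn-4-one | CC#CC(=O)CC[C@H](OCc1ccccc1)[C@H](O)c1ccc(O[Si](C(C)C)(C(C)C)C(C)C)c(OCc2ccccc2)c1
A1 | direct plan | (2R)-2-[4-(allyloxy)-3-(benzyloxy)phenyl]-7-(benzyloxy)-3-nitro-2H-chromen-5-ol | C=CCOc1ccc([C@H]2Oc3cc(OCc4ccccc4)cc(O)c3C=C2[N+](=O)[O-])cc1OCc1ccccc1
A2 | direct plan | (2R)-2-[4-(allyloxy)-3-(benzyloxy)phenyl]-7-(benzyloxy)-5-hydroxychroman-3-one | C=CCOc1ccc([C@H]2Oc3cc(OCc4ccccc4)cc(O)c3CC2=O)cc1OCc1ccccc1
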